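**Plan**
1. Retrosynthesis: the O6 isopropyl ether is the only protecting group. Ring C is cut at C4–C4a (Friedel–Crafts acylation), then at O1–C2 (vinylic substitution), then at C2–C3 (Claisen formylation).
2. This leaves 3-methoxy-4-(propan-2-yloxy)phenol (ring A with O1, from vanillin), methyl 3,4,5-trimethoxyphenylacetate (ring B, C3, C4) and methyl formate (C2).
3. Forward: rings A and B come ready-made. The formylated and tosylated arylacetate is joined to the phenol through O1–C2, the ester is hydrolysed, and ring C is closed last by C-acylation. BCl3 then frees the 6-OH.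
4. Enabling feature: C4a of ring A is para to the C7 methoxy group and ortho to O1. It is therefore the most nucleophilic carbon of ring A and can accept the C4 carbonyl as an acylium ion from an aryl vinyl ether that already carries O1, C2, C3 and ring B.
5. Stereochemistry: the target has no stereocentre. The only stereo-element on the way is the C2=C3 geometry of the acrylate intermediates, and it is equilibrated during ring closure.

Key step: step 8

Assumption: chromone numbering is used for all atom labels. Compound 8 is drawn as its hydrogen-bonded Z enol (it equilibrates with the formyl tautomer). Compounds 9–12 are drawn as the E isomers expected to predominate; any Z isomer would be carried along, since both geometries converge in step 8.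

Step 1
Reactants: 1 vanillin (4-hydroxy-3-methoxybenzaldehyde)
Product: 2 3-methoxy-4-(propan-2-yloxy)benzaldehyde
Conditions: 2-bromopropane, K2CO3, DMF, 70 °C
Reagents that add atoms: 2-bromopropane, CC(C)Br
Why: Williamson ether synthesis, in which the phenoxide is alkylated on oxygen by the secondary bromide and an excess of the bromide compensates for competing elimination.

Step 2
Reactants: 2 3-methoxy-4-(propan-2-yloxy)benzaldehyde
Product: 4 3-methoxy-4-(propan-2-yloxy)phenol, via aryl formate 3 (not isolated)
Conditions: mCPBA (1.1 equiv), CH2Cl2, 0 °C to rt; then Et3N, MeOH, rt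
Reagents that add atoms: mCPBA (3-chloroperoxybenzoic acid), OOC(=O)c1cccc(Cl)c1
Why: Baeyer–Villiger oxidation in which the electron-rich dialkoxyaryl group migrates in preference to hydrogen, followed by amine-catalysed methanolysis of the labile aryl formate.

Step 3
Reactants: 5 3,4,5-trimethoxyphenylacetic acid
Product: 6 methyl 2-(3,4,5-trimethoxyphenyl)acetate
Conditions: MeOH, H2SO4 (cat.), reflux
Reagents that add atoms: methanol, CO
Why: Fischer esterification, driven to completion by methanol as solvent.

Step 4
Reactants: 6 methyl 2-(3,4,5-trimethoxyphenyl)acetate; 7 methyl formate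
Product: 8 methyl (Z)-3-hydroxy-2-(3,4,5-trimethoxyphenyl)prop-2-enoate (enol form of the 2-formyl ester)
Conditions: NaH, THF, 0 °C to rt; then aq. HCl
Reagents that add atoms: none
Why: Crossed Claisen condensation (formylation) of the arylacetate enolate with the non-enolisable formate, pulled forward by deprotonation of the product to its sodium enolate, which on acidification should give the hydrogen-bonded Z enol.

Step 5
Reactants: 8 methyl (Z)-3-hydroxy-2-(3,4,5-trimethoxyphenyl)prop-2-enoate
Product: 9 methyl (E)-3-[(4-methylbenzenesulfonyl)oxy]-2-(3,4,5-trimethoxyphenyl)prop-2-enoate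
Conditions: TsCl, N-methylimidazole, Et3N, MeCN, 0 °C
Reagents that add atoms: p-toluenesulfonyl chloride, Cc1ccc(cc1)S(Cl)(=O)=O
Why: O-sulfonylation of a 1,3-dicarbonyl enol through the N-sulfonylimidazolium salt, in which the non-chelated enolate is expected to place the sulfonate trans to the ester.

Step 6
Reactants: 9 methyl (E)-3-[(4-methylbenzenesulfonyl)oxy]-2-(3,4,5-trimethoxyphenyl)prop-2-enoate; 4 3-methoxy-4-(propan-2-yloxy)phenol
Product: 10 methyl (E)-3-[3-methoxy-4-(propan-2-yloxy)phenoxy]-2-(3,4,5-trimethoxyphenyl)prop-2-enoate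
Conditions: K2CO3, DMF, rt to 50 °C
Reagents that add atoms: none
Why: Nucleophilic vinylic substitution by addition–elimination, in which the phenoxide adds to the unhindered C2 of the acrylate and the ester-stabilised carbanion expels tosylate, the product settling into the more stable E enol ether as the related 3-alkoxy-2-arylacrylates do.

Step 7
Reactants: 10 methyl (E)-3-[3-methoxy-4-(propan-2-yloxy)phenoxy]-2-(3,4,5-trimethoxyphenyl)prop-2-enoate
Product: 11 (E)-3-[3-methoxy-4-(propan-2-yloxy)phenoxy]-2-(3,4,5-trimethoxyphenyl)prop-2-enoic acid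
Conditions: LiOH, THF/MeOH/H2O, rt; then aq. HCl to pH 3
Reagents that add atoms: lithium hydroxide, [Li+].[OH-]
Why: Saponification of the methyl ester by acyl–oxygen cleavage, precedented for aryloxyfumarates and 3-aryloxyacrylates, whose donor-substituted double bond is a poor Michael acceptor and so keeps its aryloxy group.

Step 8
Reactants: 11 (E)-3-[3-methoxy-4-(propan-2-yloxy)phenoxy]-2-(3,4,5-trimethoxyphenyl)prop-2-enoic acid
Product: 13 7-methoxy-6-(propan-2-yloxy)-3-(3,4,5-trimethoxyphenyl)chromen-4-one, via mixed anhydride 12 (not isolated)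
Conditions: TFAA, TFA, CH2Cl2 (0.05 M), 0 °C to rt
Reagents that add atoms: none
Why: TFAA converts the acid into the mixed trifluoroacetic anhydride 12, which ionises in TFA to an acylium ion that is at the same time an aryloxy-stabilised oxocarbenium/ketene, so the C2–C3 bond loses double-bond character and the E and Z forms interconvert (reversible protonation at C3 offers a second path). Only the Z form can reach ring A, where C4a attacks the acylium carbon in an intramolecular Friedel–Crafts acylation, and loss of the proton gives the chromone and drains the equilibrium. The closest known reaction type is the acid-mediated cyclisation of 3-aryloxyacrylic and aryloxyfumaric acids to chromones. Ring C closes in the 6-exo-dig mode with respect to the acylium C≡O bond, and no stereocentre is formed. The step needs regioselectivity between the two ring-A carbons ortho to O1, and the one para to the methoxy group and next to a CH is favoured electronically and sterically over the one wedged between the two oxygens, while ring B cannot compete because attack there would form a four-membered ring. The isopropyl ether should not be ionised by TFA at this temperature.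

Step 9
Reactants: 13 7-methoxy-6-(propan-2-yloxy)-3-(3,4,5-trimethoxyphenyl)chromen-4-one
Product: 14 6-hydroxy-7-methoxy-3-(3,4,5-trimethoxyphenyl)chromen-4-one (target)
Conditions: BCl3 (1 M in CH2Cl2), CH2Cl2, −78 to 0 °C; then H2O
Reagents that add atoms: none
Why: Lewis-acid ether cleavage in which the boron-complexed isopropyl ether gives up its secondary alkyl group to chloride far faster than any methyl ether, and C5 is a CH so no methoxy group sits peri to the carbonyl for chelation-directed loss.

**Compound list**
1 | vanillin (4-hydroxy-3-methoxybenzaldehyde) | COc1cc(C=O)ccc1O | starting material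
2 | 3-methoxy-4-(propan-2-yloxy)benzaldehyde | COc1cc(C=O)ccc1OC(C)C | intermediate
3 | 3-methoxy-4-(propan-2-yloxy)phenyl formate | COc1cc(OC=O)ccc1OC(C)C | intermediate
4 | 3-methoxy-4-(propan-2-yloxy)phenol | COc1cc(O)ccc1OC(C)C | intermediate
5 | 3,4,5-trimethoxyphenylacetic acid | OC(=O)Cc1cc(OC)c(OC)c(OC)c1 | starting material
6 | methyl 2-(3,4,5-trimethoxyphenyl)acetate | COC(=O)Cc1cc(OC)c(OC)c(OC)c1 | intermediate
7 | methyl formate | COC=O | starting material
8 | methyl (Z)-3-hydroxy-2-(3,4,5-trimethoxyphenyl)prop-2-enoate | COC(=O)/C(=C\O)c1cc(OC)c(OC)c(OC)c1 | intermediate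
9 | methyl (E)-3-[(4-methylbenzenesulfonyl)oxy]-2-(3,4,5-trimethoxyphenyl)prop-2-enoate | COC(=O)/C(=C/OS(=O)(=O)c1ccc(C)cc1)c1cc(OC)c(OC)c(OC)c1 | intermediate
10 | methyl (E)-3-[3-methoxy-4-(propan-2-yloxy)phenoxy]-2-(3,4,5-trimethoxyphenyl)prop-2-enoate | COC(=O)/C(=C/Oc1ccc(OC(C)C)c(OC)c1)c1cc(OC)c(OC)c(OC)c1 | intermediate
11 | (E)-3-[3-methoxy-4-(propan-2-yloxy)phenoxy]-2-(3,4,5-trimethoxyphenyl)prop-2-enoic acid | OC(=O)/C(=C/Oc1ccc(OC(C)C)c(OC)c1)c1cc(OC)c(OC)c(OC)c1 | intermediate
12 | mixed anhydride of 11 with trifluoroacetic acid | FC(F)(F)C(=O)OC(=O)/C(=C/Oc1ccc(OC(C)C)c(OC)c1)c1cc(OC)c(OC)c(OC)c1 | intermediate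
13 | 7-methoxy-6-(propan-2-yloxy)-3-(3,4,5-trimethoxyphenyl)chromen-4-one | COc1cc2occ(-c3cc(OC)c(OC)c(OC)c3)c(=O)c2cc1OC(C)C | intermediate
14 | 6-hydroxy-7-methoxy-3-(3,4,5-trimethoxyphenyl)chromen-4-one | COc1cc2occ(-c3cc(OC)c(OC)c(OC)c3)c(=O)c2cc1O | target

**Totals**
Total steps: 9. Longest linear sequence: 7 steps (steps 3–9, from 5). The ring-A branch from vanillin is 2 steps before the union in step 6.

**Steps most likely to fail**

Step 8. Risk: the E-to-Z equilibration of the activated acid may lag behind acid-induced cleavage of the aryl vinyl ether, so that too little Z acylium is available for ring closure. Fallback (sets out from 11, returns at 13): the same C4–C4a bond is closed one oxidation level lower, where no alkene geometry exists. Hydrogenation of 11 (H2, Pd/C, EtOAc, rt) should give racemic 3-[3-methoxy-4-(propan-2-yloxy)phenoxy]-2-(3,4,5-trimethoxyphenyl)propanoic acid F1. TFAA/TFA in CH2Cl2 should convert it through its mixed trifluoroacetic anhydride F2 into racemic 7-methoxy-6-(propan-2-yloxy)-3-(3,4,5-trimethoxyphenyl)chroman-4-one F3, the classical chroman-4-one closure of 3-aryloxypropanoic acids. Dehydrogenation with DDQ (2,3-dichloro-5,6-dicyano-1,4-benzoquinone) in 1,4-dioxane at reflux returns the route to 13.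

Step 6. Risk: sulfonyl transfer, that is attack of the phenoxide at sulfur of the enol tosylate in place of C2, which would return the enolate of 8 and consume the phenol as its tosylate. Fallback (sets out from 8, returns at 10): the sulfonate is replaced by a leaving group whose only electrophilic site is carbon. Vilsmeier-type chlorination of 8 ((COCl)2, DMF (cat.), CH2Cl2, 0 °C to rt) should give methyl 3-chloro-2-(3,4,5-trimethoxyphenyl)prop-2-enoate F4 as an E/Z mixture. The potassium salt of 4 (K2CO3, DMF) then displaces chloride by addition–elimination, the classical exchange of β-chlorovinyl carbonyl compounds with phenoxides, to give 10.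

Step 9. Risk: over-dealkylation, i.e. loss of a methyl group (at O7 through the neighbouring O6–boron species, or at the central oxygen of ring B) alongside the isopropyl group. Fallback (sets out from 1, uses 9, returns at 14): the phenol is carried as a benzyl ether, which is removed by hydrogenolysis without any Lewis acid. Vanillin 1 with benzyl bromide (K2CO3, DMF) should give 4-(benzyloxy)-3-methoxybenzaldehyde F5. mCPBA and then Et3N/MeOH convert it through 4-(benzyloxy)-3-methoxyphenyl formate F6 into 4-(benzyloxy)-3-methoxyphenol F7. Substitution on tosylate 9 (K2CO3, DMF) gives methyl (E)-3-[4-(benzyloxy)-3-methoxyphenoxy]-2-(3,4,5-trimethoxyphenyl)prop-2-enoate F8, and LiOH gives (E)-3-[4-(benzyloxy)-3-methoxyphenoxy]-2-(3,4,5-trimethoxyphenyl)prop-2-enoic acid F9. TFAA/TFA closes ring C through the mixed trifluoroacetic anhydride F10 to 6-(benzyloxy)-7-methoxy-3-(3,4,5-trimethoxyphenyl)chromen-4-one F11. H2 over Pd/C in EtOAc/MeOH at rt then gives 14.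

**Further compounds**
F1 | step 8 | racemic 3-[3-methoxy-4-(propan-2-yloxy)phenoxy]-2-(3,4,5-trimethoxyphenyl)propanoic acid | OC(=O)C(COc1ccc(OC(C)C)c(OC)c1)c1cc(OC)c(OC)c(OC)c1
F2 | step 8 | mixed anhydride of F1 with trifluoroacetic acid (racemic) | FC(F)(F)C(=O)OC(=O)C(COc1ccc(OC(C)C)c(OC)c1)c1cc(OC)c(OC)c(OC)c1
F3 | step 8 | racemic 7-methoxy-6-(propan-2-yloxy)-3-(3,4,5-trimethoxyphenyl)chroman-4-one | COc1cc2OCC(c3cc(OC)c(OC)c(OC)c3)C(=O)c2cc1OC(C)C
F4 | step 6 | methyl 3-chloro-2-(3,4,5-trimethoxyphenyl)prop-2-enoate (E/Z mixture) | COC(=O)C(=CCl)c1cc(OC)c(OC)c(OC)c1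
F5 | step 9 | 4-(benzyloxy)-3-methoxybenzaldehyde | COc1cc(C=O)ccc1OCc1ccccc1
F6 | step 9 | 4-(benzyloxy)-3-methoxyphenyl formate | COc1cc(OC=O)ccc1OCc1ccccc1
F7 | step 9 | 4-(benzyloxy)-3-methoxyphenol | COc1cc(O)ccc1OCc1ccccc1
F8 | step 9 | methyl (E)-3-[4-(benzyloxy)-3-methoxyphenoxy]-2-(3,4,5-trimethoxyphenyl)prop-2-enoate | COC(=O)/C(=C/Oc1ccc(OCc2ccccc2)c(OC)c1)c1cc(OC)c(OC)c(OC)c1
F9 | step 9 | (E)-3-[4-(benzyloxy)-3-methoxyphenoxy]-2-(3,4,5-trimethoxyphenyl)prop-2-enoic acid | OC(=O)/C(=C/Oc1ccc(OCc2ccccc2)c(OC)c1)c1cc(OC)c(OC)c(OC)c1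
F10 | step 9 | mixed anhydride of F9 with trifluoroacetic acid | FC(F)(F)C(=O)OC(=O)/C(=C/Oc1ccc(OCc2ccccc2)c(OC)c1)c1cc(OC)c(OC)c(OC)c1
F11 | step 9 | 6-(benzyloxy)-7-methoxy-3-(3,4,5-trimethoxyphenyl)chromen-4-one | COc1cc2occ(-c3cc(OC)c(OC)c(OC)c3)c(=O)c2cc1OCc1ccccc1
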